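Of the constants of this flask none is given, so a working number has to come from Sunday's run, which is the same flask followed up to 50.0 s.

- Sunday's: substrate 20 mM; solid reagent 50 mM; catalyst 0.26 mM; added ligand 0.19 mM; the very flask that is asked about, followed so far
- flask: substrate 20 mM; solid reagent 50.0 mM; catalyst 0.26 mM; added ligand 0.19 mM; time 3.0 min

Sunday's run (percent of the substrate charged)

| time / s | target / % |
|---|---|
| 10.0 | 2 |
| 12.0 | 1 |
| 20.0 | 3 |
| 30.0 | 8 |
| 50.0 | 19 |

(standard deviation of a reading: 2 percentage points)

- as a solid, counted per litre of solution: solid reagent
- the earlier runs were read with a standard deviation of 2 percentage points
- at the start none of the solid reagent is in solution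
- coupling partner is what solid reagent becomes in solution

- target at 3.0 min, in percent of the substrate charged
- concentration of coupling partner in solution at 50 s, in percent of saturation
- the change that raises the amount of target at 3.0 min, in percent of the substrate charged most ("none" if none brings more than 2 percentage points) (epsilon / beta / delta / none)
- amount of target at 3.0 min, in percent of the substrate charged, after beta

- epsilon: doubling the solubility of the solid reagent, all else as stated
- beta: doubling the amount of catalyst, all else as stated
- delta: doubling the dissolution coefficient of the solid reagent, all else as stated

A rule of thumb suits the lag in Sunday's run: the fraction of the substrate charged that has become target is taken to grow as the square of the time. The reading of 19% at 50.0 s gives 115 s for the square-law time, the time at which that square would reach the whole charge. At 30.0 s the rule puts 6.81% against a reading of 8%, with a scatter of 2 percentage points.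

The border of the rule is a ratio of one between time and square-law time. The asked time stands at 1.57 on that ratio, and the square there gives 2.45 charges, more than the one charge in the flask. Substrate used is a small correction early on, and letting the growth act on what remains turns the fraction into one minus the exponential of minus the square. The reckoning held to here is therefore 91.5% of target at 3.0 min. Sunday's run varies none of the three changes, so its readings give no ranking of them.

The forecast gave 84% (66% to 95%), lower than this reckoning, with 40% of saturation at 50 s, beta as best change and 96% after it, reasoning that “This lag suggests the rate follows the coupling partner”.

The flask gives 66.4% of target at 3.0 min and 64.9% of saturation at 50 s. The change that gains most is beta, doubling the catalyst, with 20 points to reach 86.2%, against 9.5 points for solubility and 3.3 points for the dissolution coefficient.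

    substrate + catalyst → catalyst + intermediate (k = 195 M⁻¹ s⁻¹)
    2 substrate → self-condensation product (k = 0.608 M⁻¹ s⁻¹)
    catalyst + added ligand ⇌ idle complex, settled at all times (K = 2700 M⁻¹)
    solid reagent ⇌ coupling partner, rate k4*(cs4 - [coupling partner]) while solid is left; crystals form when [coupling partner] > cs4 (solubility = 14.0 mM, k = 0.0324 s⁻¹)
    coupling partner + catalyst + intermediate → catalyst + target (k = 6420 M⁻² s⁻¹)

Just after the start, this flask's substrate enters intermediate 1.6 times as fast as it goes to self-condensation product, and at 0.856 min that momentary ratio of rates is 17. The flask carries 22.7% as self-condensation product at 3.00 min and holds 77.3% of target at 30.0 min; at 1.50 min the square gives 61.2% and the flask holds 39.0%. Catalyst stands in both steps towards target, and with the square-law time taken as inverse in catalyst, the neighbour flask with 0.065 mM has 459 s, its asked time lies inside the border, and the square gives 15.4%. That neighbour flask holds 14.8% of target.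

The data were generated by integration from invented constants; noise was put on by code.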